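The seven-membered ring (C5–C6–C7–C8–C9–C10–C11) holds an aldol pattern: carbinol C7 lies next to quaternary C6, whose C13 is oxygenated, and is 1,3-anti to O9. The C6–C7 bond is therefore closed last, by a Lewis-acid aldol cyclisation of a C6=C13 enol acetate onto a C7 aldehyde. One operation forms the ring, sets C6 and C7, and passes the enol acetyl group to O7 as the 7-acetate. The precursor is a verbenone-type bicyclo[3.1.1]heptenone whose C5 and C10 carry two arms on the same cyclobutane face; this core comes from an intramolecular vinylketene–alkene [2+2] cycloaddition of an acyclic dienoic acid made by two catalytic asymmetric aldol additions.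

Key step: step 16

Remark: C-labels are those of the longipinane skeleton of the target (C1 ketone, C2=C3 with C12 methyl, bridgeheads C4 and C11, C5 H, C6 with C13 = CH2O and C14 = CH3, C7 OAc, C8, C9 O-ester, C10 with C15 methyl); both unsaturated esters are read as (Z)-2-methylbut-2-enoates (angelates); where an alkene geometry is lost in the next step the SMILES leaves it open.

Step 1
Reactants: 1 (2E)-4-acetoxy-2-methylbut-2-enal; 2 trimethyl(vinyloxy)silane
Product: 4 (2E,4R)-4-hydroxy-6,6-dimethoxy-3-methylhex-2-en-1-yl acetate, via trichlorosilyl aldolate 3 (not isolated)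
Conditions: SiCl4, chiral binaphthyldiamine-derived bisphosphoramide (5 mol%, enantiomer chosen for Re-face addition), i-Pr2NEt, CH2Cl2, −78 °C; then MeOH, −78 °C to rt; NaHCO3
Reagents that add atoms: trimethyl(vinyloxy)silane C=CO[Si](C)(C)C; methanol CO
Why: SiCl4 activated by the chiral bisphosphoramide acts as a chiral Lewis acid in a Mukaiyama-type crossed aldol addition of the acetaldehyde enol silane to the α-branched enal, catalyst-controlled Re-face attack setting C9 (R), and methanolysis of the chlorosilyl aldolate traps the labile β-oxy aldehyde as its dimethyl acetal.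

Step 2
Reactants: 4 (2E,4R)-4-hydroxy-6,6-dimethoxy-3-methylhex-2-en-1-yl acetate
Product: 5 (2E,4R)-4-[(tert-butyldimethylsilyl)oxy]-6,6-dimethoxy-3-methylhex-2-en-1-yl acetate
Conditions: t-BuMe2SiCl, imidazole, DMF, rt
Reagents that add atoms: tert-butylchlorodimethylsilane CC(C)(C)[Si](C)(C)Cl
Why: Standard silylation (silyl chloride/imidazole) of the secondary allylic alcohol masks O9 until the end of the route.

Step 3
Reactants: 5 (2E,4R)-4-[(tert-butyldimethylsilyl)oxy]-6,6-dimethoxy-3-methylhex-2-en-1-yl acetate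
Product: 6 (2E,4R)-4-[(tert-butyldimethylsilyl)oxy]-6,6-dimethoxy-3-methylhex-2-en-1-ol
Conditions: K2CO3 (cat.), MeOH, 0 °C
Reagents that add atoms: none
Why: Base-catalysed transesterification removes the primary acetate while the silyl ether and the acetal are inert to methoxide.

Step 4
Reactants: 6 (2E,4R)-4-[(tert-butyldimethylsilyl)oxy]-6,6-dimethoxy-3-methylhex-2-en-1-ol
Product: 7 (2E,4R)-4-[(tert-butyldimethylsilyl)oxy]-6,6-dimethoxy-3-methylhex-2-enal
Conditions: MnO2, CH2Cl2, rt
Reagents that add atoms: none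
Why: MnO2 oxidation of the primary allylic alcohol gives the enal without touching the alkene geometry or the acid-sensitive groups.

Step 5
Reactants: 8 methyl 3-methylbut-2-enoate
Product: 9 tert-butyl[(1-methoxy-3-methylbuta-1,3-dien-1-yl)oxy]dimethylsilane (ketene acetal isomers)
Conditions: LiN(i-Pr)2, THF, −78 °C; t-BuMe2SiCl, DMPU
Reagents that add atoms: tert-butylchlorodimethylsilane CC(C)(C)[Si](C)(C)Cl
Why: Kinetic γ-deprotonation of the senecioate gives the extended lithium dienolate, whose O-silylation furnishes the silyl dienol ether needed as vinylogous donor.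

Step 6
Reactants: 7 (2E,4R)-4-[(tert-butyldimethylsilyl)oxy]-6,6-dimethoxy-3-methylhex-2-enal; 9 tert-butyl[(1-methoxy-3-methylbuta-1,3-dien-1-yl)oxy]dimethylsilane
Product: 10 methyl (2E,5S,6E,8R)-8-[(tert-butyldimethylsilyl)oxy]-5-hydroxy-10,10-dimethoxy-3,7-dimethyldeca-2,6-dienoate
Conditions: SiCl4, chiral bisphosphoramide (5 mol%, enantiomer chosen for Si-face addition), i-Pr2NEt, CH2Cl2, −78 °C; aq NaHCO3
Reagents that add atoms: silyl dienol ether 9 COC(O[Si](C)(C)C(C)(C)C)=CC(C)=C
Why: Vinylogous Mukaiyama aldol addition under chiral Lewis-base/SiCl4 catalysis, in which the dienol ether reacts at its γ-carbon to give the (E)-enoate and catalyst-controlled Si-face attack sets C1 (S) irrespective of the remote C9 centre.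

Step 7
Reactants: 10 methyl (2E,5S,6E,8R)-8-[(tert-butyldimethylsilyl)oxy]-5-hydroxy-10,10-dimethoxy-3,7-dimethyldeca-2,6-dienoate
Product: 11 (2E,5S,6E,8R)-8-[(tert-butyldimethylsilyl)oxy]-5-hydroxy-10,10-dimethoxy-3,7-dimethyldeca-2,6-dienoic acid
Conditions: LiOH, THF/MeOH/H2O, 40 °C; NaH2PO4 to pH 5
Reagents that add atoms: lithium hydroxide [Li+].[OH-]
Why: Saponification of the β,β-disubstituted enoate with hydroxide, followed by buffered acidification that keeps the acetal and the silyl ether intact.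

Step 8
Reactants: 11 (2E,5S,6E,8R)-8-[(tert-butyldimethylsilyl)oxy]-5-hydroxy-10,10-dimethoxy-3,7-dimethyldeca-2,6-dienoic acid
Product: 12 triethylsilyl (2E,5S,6E,8R)-8-[(tert-butyldimethylsilyl)oxy]-10,10-dimethoxy-3,7-dimethyl-5-[(triethylsilyl)oxy]deca-2,6-dienoate
Conditions: Et3SiCl (2.5 equiv), imidazole, DMF, 0 °C to rt
Reagents that add atoms: chlorotriethylsilane CC[Si](Cl)(CC)CC
Why: Silyl chloride/imidazole silylates both the C1 hydroxyl and the carboxylic acid, the silyl ester serving as a neutral precursor of the acid chloride.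

Step 9
Reactants: 12 triethylsilyl (2E,5S,6E,8R)-8-[(tert-butyldimethylsilyl)oxy]-10,10-dimethoxy-3,7-dimethyl-5-[(triethylsilyl)oxy]deca-2,6-dienoate
Product: 15 (4S)-7-methyl-2-methylidene-7-[(1R)-1-(tert-butyldimethylsilyloxy)-3,3-dimethoxypropyl]-4-(triethylsilyloxy)bicyclo[3.1.1]heptan-6-one (7-methyl syn and side chain anti to the C2–C4 bridge; 4-silyloxy group facing the C6 bridge), via acid chloride 13 (not isolated), via vinylketene 14 (not isolated)
Conditions: (COCl)2, DMF (cat.), CH2Cl2, 0 °C; then slow addition to Et3N, toluene, 110 °C, high dilution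
Reagents that add atoms: none
Why: The silyl ester gives the enoyl chloride under neutral conditions, γ-dehydrochlorination gives a vinylketene, and an intramolecular crossed [2+2] ketene–alkene cycloaddition (ketene carbonyl carbon to C11, α-carbon to C10) builds the cyclobutanone; the (E)-alkene places the C15 methyl syn and the C9 arm anti to the C1–C3 bridge, and allylic 1,3-strain (C1–H, not C1–OSiEt3, next to the C15 methyl) selects the alkene face, so that C1 (S) fixes C4, C10 and C11.

Step 10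
Reactants: 15 bicyclic cyclobutanone (as in step 9)
Product: 16 7-methyl-4-methylidene-7-[(1R)-1-(tert-butyldimethylsilyloxy)-3,3-dimethoxypropyl]bicyclo[3.1.1]heptane-2,6-dione (ring configuration as in 15)
Conditions: 2-iodoxybenzoic acid (IBX), DMSO, rt; used without delay
Reagents that add atoms: none
Why: IBX in DMSO removes the triethylsilyl ether oxidatively (the bulkier tert-butyldimethylsilyl ether persists) and gives the C1 ketone, erasing the C1 centre once it has relayed its information to the ring system.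

Step 11
Reactants: 16 exo-methylene dione (as in step 10)
Product: 17 2-(tert-butyldimethylsilyloxy)-7-methyl-4-methylidene-7-[(1R)-1-(tert-butyldimethylsilyloxy)-3,3-dimethoxypropyl]bicyclo[3.1.1]hept-2-en-6-one
Conditions: t-BuMe2SiOTf, Et3N, CH2Cl2, −78 °C
Reagents that add atoms: tert-butyldimethylsilyl triflate CC(C)(C)[Si](C)(C)OS(=O)(=O)C(F)(F)F
Why: Soft enolisation (silyl triflate/amine) at C2, the only enolisable position since C11 is a bridgehead, gives the 2-silyloxy-1,3-diene, which masks the later enone against hydride and makes the C1–C3 bridge flat.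

Step 12
Reactants: 17 silyloxydiene cyclobutanone (as in step 11); 18 diethyl (1-cyanoethyl)phosphonate
Product: 19 2-{2-(tert-butyldimethylsilyloxy)-7-methyl-4-methylidene-7-[(1R)-1-(tert-butyldimethylsilyloxy)-3,3-dimethoxypropyl]bicyclo[3.1.1]hept-2-en-6-ylidene}propanenitrile (alkene isomers)
Conditions: LiN(SiMe3)2, THF, −78 °C to rt
Reagents that add atoms: diethyl (1-cyanoethyl)phosphonate CCOP(=O)(OCC)C(C)C#N
Why: Horner–Wadsworth–Emmons olefination of the strained cyclobutanone by the small cyano-stabilised phosphonate anion, which can reach C5 over the flat diene bridge; the geometry of the new alkene is lost in step 14.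

Step 13
Reactants: 19 alkylidene nitrile (as in step 12)
Product: 20 2-{2-(tert-butyldimethylsilyloxy)-7-methyl-4-methylidene-7-[(1R)-1-(tert-butyldimethylsilyloxy)-3,3-dimethoxypropyl]bicyclo[3.1.1]hept-2-en-6-ylidene}propanal (alkene isomers)
Conditions: i-Bu2AlH, toluene, −78 °C; aq KNa tartrate, SiO2
Reagents that add atoms: water O
Why: Partial reduction of the nitrile by i-Bu2AlH stops at the N-aluminio imine, which is hydrolysed on work-up to the enal while silyl ethers, diene and acetal are untouched.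

Step 14
Reactants: 20 alkylidene aldehyde (as in step 13)
Product: 21 2-{2-(tert-butyldimethylsilyloxy)-7-methyl-4-methylidene-7-[(1R)-1-(tert-butyldimethylsilyloxy)-3,3-dimethoxypropyl]bicyclo[3.1.1]hept-2-en-6-yl}prop-1-en-1-yl acetate (H-6 syn to the diene bridge, the C6 arm on the same cyclobutane face as the C7 side chain; enol isomers)
Conditions: [(Ph3P)CuH]6 (0.4 equiv), benzene, rt; then Ac2O, 0 °C
Reagents that add atoms: acetic anhydride CC(=O)OC(C)=O
Why: Conjugate reduction with the Stryker reagent delivers hydride to C5 from the face of the flat diene bridge, the other face being covered by the C9 arm on C10, so H5 ends syn to the bridge and the C6 arm next to the C9 arm; the copper enolate is O-acetylated to the enol acetate.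

Step 15
Reactants: 21 enol acetate acetal (as in step 14)
Product: 23 2-{4,7-dimethyl-2-oxo-7-[(1R)-1-(tert-butyldimethylsilyloxy)-3-oxopropyl]bicyclo[3.1.1]hept-3-en-6-yl}prop-1-en-1-yl acetate (ring configuration as in 21; enol isomers), via exo-methylene ketone 22 (not isolated)
Conditions: PPTS, acetone/H2O (10:1), 35 °C; then Et3N (cat.), CH2Cl2, 0 °C
Reagents that add atoms: water O
Why: Mild aqueous acid hydrolyses the dimethyl acetal and the silyl dienol ether but not the enol acetate or the secondary silyl ether, and amine-catalysed conjugation moves the exocyclic alkene into the C2=C3 position.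

Step 16
Reactants: 23 enol acetate aldehyde (as in step 15)
Product: 24 7-acetoxy-9-(tert-butyldimethylsilyloxy)-1-oxolongipin-2-en-13-al (7-OAc trans to 9-O; formyl C13 cis to 9-O; C14 methyl cis to 7-OAc)
Conditions: BF3·OEt2 (1.2 equiv), CH2Cl2, −78 to −40 °C; aq NaHCO3
Reagents that add atoms: none
Why: BF3 binds the C7 aldehyde, the C6=C13 enol acetate attacks it through its fully substituted carbon, and the resulting acetoxycarbenium ion is discharged by transfer of the acetyl group to the new C7 alkoxide through a six-membered array, giving the 7-acetate and the C13 aldehyde directly. The closest known reaction is the Lewis-acid (Mukaiyama-type) aldol addition of enol esters and enol silanes to aldehydes, here run intramolecularly. The seven-membered carbocycle closes in a 7-(enolexo)-exo-trig mode onto a cis-1,3-disubstituted cyclobutane whose two arms already hold C6 and C7 within bonding distance. C7 is controlled by the C9 silyloxy group: in the twist transition state the complexed carbonyl oxygen avoids the syn-parallel C9–O dipole (1,3-anti induction in an open transition state), giving 7-O trans to 9-O. C6 is controlled by the antiperiplanar arrangement of C6=C13 and C7=O, which keeps the acetoxy-bearing terminus away from the boron-bound oxygen and so puts C13 cis to O9 and the C14 methyl cis to O7. The step needs the aldehyde to react in preference to the enone and the β-silyloxy group to stay; only one enol nucleophile is present, C6 cannot reach the enone, and a monodentate Lewis acid at low temperature secures the rest.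

Step 17
Reactants: 24 tricyclic acetoxy aldehyde (as in step 16)
Product: 25 7-acetoxy-9-(tert-butyldimethylsilyloxy)-13-hydroxylongipin-2-en-1-one
Conditions: NaBH(OAc)3, AcOH, 1,2-dichloroethane, rt
Reagents that add atoms: none
Why: NaBH(OAc)3 reduces the aldehyde chemoselectively in the presence of the conjugated ketone and the acetate, and its non-basic medium suppresses 1,3-acetyl migration to the new primary alcohol.

Step 18
Reactants: 25 7-acetoxy-9-(tert-butyldimethylsilyloxy)-13-hydroxylongipin-2-en-1-one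
Product: 26 7-acetoxy-9,13-dihydroxylongipin-2-en-1-one
Conditions: HF·pyridine, pyridine, THF, 0 °C to rt
Reagents that add atoms: none
Why: Fluoride-mediated cleavage of the silyl ether under buffered acidic conditions that do not move the 7-acetate.

Step 19
Reactants: 26 7-acetoxy-9,13-dihydroxylongipin-2-en-1-one; 27 angelic acid, (2Z)-2-methylbut-2-enoic acid
Product: 29 target CNP0364726.1, 7-acetoxy-9,13-bis[(2Z)-2-methylbut-2-enoyloxy]longipin-2-en-1-one, via mixed anhydride 28 (not isolated)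
Conditions: 27, 2,4,6-trichlorobenzoyl chloride, Et3N, toluene, rt; then 26, 80 °C
Reagents that add atoms: angelic acid C/C=C(/C)C(=O)O
Why: Yamaguchi esterification through the mixed 2,4,6-trichlorobenzoic anhydride, run without a nucleophilic amine catalyst so that the (Z)-geometry of the angelate is kept, acylates both the primary C13 and the secondary C9 hydroxyl.

Compound list
1 | (2E)-4-acetoxy-2-methylbut-2-enal | O=C/C(C)=C/COC(C)=O | starting material
2 | trimethyl(vinyloxy)silane | C=CO[Si](C)(C)C | starting material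
3 | (2E,4R)-3-methyl-6-oxo-4-(trichlorosilyloxy)hex-2-en-1-yl acetate | O=CC[C@@H](O[Si](Cl)(Cl)Cl)/C(C)=C/COC(C)=O | intermediate (not isolated)
4 | (2E,4R)-4-hydroxy-6,6-dimethoxy-3-methylhex-2-en-1-yl acetate | COC(OC)C[C@@H](O)/C(C)=C/COC(C)=O | intermediate
5 | (2E,4R)-4-[(tert-butyldimethylsilyl)oxy]-6,6-dimethoxy-3-methylhex-2-en-1-yl acetate | COC(OC)C[C@@H](O[Si](C)(C)C(C)(C)C)/C(C)=C/COC(C)=O | intermediate
6 | (2E,4R)-4-[(tert-butyldimethylsilyl)oxy]-6,6-dimethoxy-3-methylhex-2-en-1-ol | COC(OC)C[C@@H](O[Si](C)(C)C(C)(C)C)/C(C)=C/CO | intermediate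
7 | (2E,4R)-4-[(tert-butyldimethylsilyl)oxy]-6,6-dimethoxy-3-methylhex-2-enal | COC(OC)C[C@@H](O[Si](C)(C)C(C)(C)C)/C(C)=C/C=O | intermediate
8 | methyl 3-methylbut-2-enoate | COC(=O)C=C(C)C | starting material
9 | tert-butyl[(1-methoxy-3-methylbuta-1,3-dien-1-yl)oxy]dimethylsilane | COC(O[Si](C)(C)C(C)(C)C)=CC(C)=C | intermediate
10 | methyl (2E,5S,6E,8R)-8-[(tert-butyldimethylsilyl)oxy]-5-hydroxy-10,10-dimethoxy-3,7-dimethyldeca-2,6-dienoate | COC(OC)C[C@@H](O[Si](C)(C)C(C)(C)C)/C(C)=C/[C@@H](O)C/C(C)=C/C(=O)OC | intermediate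
11 | (2E,5S,6E,8R)-8-[(tert-butyldimethylsilyl)oxy]-5-hydroxy-10,10-dimethoxy-3,7-dimethyldeca-2,6-dienoic acid | COC(OC)C[C@@H](O[Si](C)(C)C(C)(C)C)/C(C)=C/[C@@H](O)C/C(C)=C/C(=O)O | intermediate
12 | triethylsilyl (2E,5S,6E,8R)-8-[(tert-butyldimethylsilyl)oxy]-10,10-dimethoxy-3,7-dimethyl-5-[(triethylsilyl)oxy]deca-2,6-dienoate | COC(OC)C[C@@H](O[Si](C)(C)C(C)(C)C)/C(C)=C/[C@@H](O[Si](CC)(CC)CC)C/C(C)=C/C(=O)O[Si](CC)(CC)CC | intermediate
13 | (2E,5S,6E,8R)-8-[(tert-butyldimethylsilyl)oxy]-10,10-dimethoxy-3,7-dimethyl-5-[(triethylsilyl)oxy]deca-2,6-dienoyl chloride | COC(OC)C[C@@H](O[Si](C)(C)C(C)(C)C)/C(C)=C/[C@@H](O[Si](CC)(CC)CC)C/C(C)=C/C(Cl)=O | intermediate (not isolated)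
14 | (5S,6E,8R)-8-[(tert-butyldimethylsilyl)oxy]-10,10-dimethoxy-7-methyl-3-methylidene-5-[(triethylsilyl)oxy]deca-1,6-dien-1-one (vinylketene) | COC(OC)C[C@@H](O[Si](C)(C)C(C)(C)C)/C(C)=C/[C@@H](O[Si](CC)(CC)CC)CC(=C)C=C=O | intermediate (not isolated)
15 | (4S)-7-methyl-2-methylidene-7-[(1R)-1-(tert-butyldimethylsilyloxy)-3,3-dimethoxypropyl]-4-(triethylsilyloxy)bicyclo[3.1.1]heptan-6-one | O=C2[C@H]3[C@@H](O[Si](CC)(CC)CC)CC(=C)[C@@H]2[C@@]3(C)[C@H](O[Si](C)(C)C(C)(C)C)CC(OC)OC | intermediate
16 | 7-methyl-4-methylidene-7-[(1R)-1-(tert-butyldimethylsilyloxy)-3,3-dimethoxypropyl]bicyclo[3.1.1]heptane-2,6-dione | O=C2[C@H]3C(=O)CC(=C)[C@@H]2[C@@]3(C)[C@H](O[Si](C)(C)C(C)(C)C)CC(OC)OC | intermediate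
17 | 2-(tert-butyldimethylsilyloxy)-7-methyl-4-methylidene-7-[(1R)-1-(tert-butyldimethylsilyloxy)-3,3-dimethoxypropyl]bicyclo[3.1.1]hept-2-en-6-one | O=C2[C@H]3C(O[Si](C)(C)C(C)(C)C)=CC(=C)[C@@H]2[C@@]3(C)[C@H](O[Si](C)(C)C(C)(C)C)CC(OC)OC | intermediate
18 | diethyl (1-cyanoethyl)phosphonate | CCOP(=O)(OCC)C(C)C#N | starting material
19 | 2-{2-(tert-butyldimethylsilyloxy)-7-methyl-4-methylidene-7-[(1R)-1-(tert-butyldimethylsilyloxy)-3,3-dimethoxypropyl]bicyclo[3.1.1]hept-2-en-6-ylidene}propanenitrile | N#CC(C)=C2[C@H]3C(O[Si](C)(C)C(C)(C)C)=CC(=C)[C@@H]2[C@@]3(C)[C@H](O[Si](C)(C)C(C)(C)C)CC(OC)OC | intermediate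
20 | 2-{2-(tert-butyldimethylsilyloxy)-7-methyl-4-methylidene-7-[(1R)-1-(tert-butyldimethylsilyloxy)-3,3-dimethoxypropyl]bicyclo[3.1.1]hept-2-en-6-ylidene}propanal | O=CC(C)=C2[C@H]3C(O[Si](C)(C)C(C)(C)C)=CC(=C)[C@@H]2[C@@]3(C)[C@H](O[Si](C)(C)C(C)(C)C)CC(OC)OC | intermediate
21 | 2-{2-(tert-butyldimethylsilyloxy)-7-methyl-4-methylidene-7-[(1R)-1-(tert-butyldimethylsilyloxy)-3,3-dimethoxypropyl]bicyclo[3.1.1]hept-2-en-6-yl}prop-1-en-1-yl acetate | CC(=O)OC=C(C)[C@@H]2[C@H]3C(O[Si](C)(C)C(C)(C)C)=CC(=C)[C@@H]2[C@@]3(C)[C@H](O[Si](C)(C)C(C)(C)C)CC(OC)OC | intermediate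
22 | 2-{7-methyl-4-methylidene-2-oxo-7-[(1R)-1-(tert-butyldimethylsilyloxy)-3-oxopropyl]bicyclo[3.1.1]heptan-6-yl}prop-1-en-1-yl acetate | CC(=O)OC=C(C)[C@@H]2[C@H]3C(=O)CC(=C)[C@@H]2[C@@]3(C)[C@H](O[Si](C)(C)C(C)(C)C)CC=O | intermediate (not isolated)
23 | 2-{4,7-dimethyl-2-oxo-7-[(1R)-1-(tert-butyldimethylsilyloxy)-3-oxopropyl]bicyclo[3.1.1]hept-3-en-6-yl}prop-1-en-1-yl acetate | CC(=O)OC=C(C)[C@@H]2[C@H]3C(=O)C=C(C)[C@@H]2[C@@]3(C)[C@H](O[Si](C)(C)C(C)(C)C)CC=O | intermediate
24 | 7-acetoxy-9-(tert-butyldimethylsilyloxy)-1-oxolongipin-2-en-13-al | O=C[C@]1(C)[C@@H]2[C@H]3C(=O)C=C(C)[C@@H]2[C@@]3(C)[C@H](O[Si](C)(C)C(C)(C)C)C[C@H]1OC(C)=O | intermediate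
25 | 7-acetoxy-9-(tert-butyldimethylsilyloxy)-13-hydroxylongipin-2-en-1-one | OC[C@]1(C)[C@@H]2[C@H]3C(=O)C=C(C)[C@@H]2[C@@]3(C)[C@H](O[Si](C)(C)C(C)(C)C)C[C@H]1OC(C)=O | intermediate
26 | 7-acetoxy-9,13-dihydroxylongipin-2-en-1-one | OC[C@]1(C)[C@@H]2[C@H]3C(=O)C=C(C)[C@@H]2[C@@]3(C)[C@H](O)C[C@H]1OC(C)=O | intermediate
27 | angelic acid, (2Z)-2-methylbut-2-enoic acid | C/C=C(/C)C(=O)O | starting material
28 | (2Z)-2-methylbut-2-enoic 2,4,6-trichlorobenzoic anhydride | C/C=C(/C)C(=O)OC(=O)c1c(Cl)cc(Cl)cc1Cl | intermediate (not isolated)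
29 | target CNP0364726.1, 7-acetoxy-9,13-bis[(2Z)-2-methylbut-2-enoyloxy]longipin-2-en-1-one | C/C=C(/C)C(=O)OC[C@]1(C)[C@@H]2[C@H]3C(=O)C=C(C)[C@@H]2[C@@]3(C)[C@H](OC(=O)/C(C)=C\C)C[C@H]1OC(C)=O | target

Total step count: 19. Longest linear sequence: 18 (steps 1–4 and 6–19; step 5 is a one-step branch).

Steps most likely to fail

Step 16. The enol acetate may be too weak a nucleophile for the BF3-bound aldehyde, so that β-elimination of the silyloxy group overtakes C–C bonding, and a synclinal approach would erode the facial selectivity at C6. The fallback sets out from 23 and changes from electrophile activation to a metal enolate: Bu3SnOMe cleaves the enol acetate to the tributylstannyl enolate F1, which on warming closes the ring by tin-enolate aldol addition and gives after aqueous work-up the hydroxy aldehyde F2; acetylation (Ac2O, pyridine, DMAP) returns to the route at 24.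

Step 9. Dimerisation and polymerisation of the vinylketene may outrun its intramolecular capture, because the alkene carries two allylic silyloxy groups and is a poor nucleophile. The fallback sets out from 12 by way of the acid chloride 13 and uses the more electrophilic nitrogen analogue of the ketene: quenching 13 with pyrrolidine gives the amide F3; Tf2O and 2,4,6-collidine convert it into a vinylketeniminium ion whose intramolecular [2+2] cycloaddition gives the cyclobutaniminium triflate F4; hydrolysis with aqueous NaHCO3 returns to the route at 15.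

Step 14. Hydride transfer to the fully substituted β-carbon C5 may be too slow, leaving 1,2-reduction of the aldehyde or no reaction. The fallback sets out from 19 and moves the conjugate reduction one step earlier and to an electron-transfer mechanism: SmI2 with t-BuOH in THF/DMA reduces the unsaturated nitrile to the saturated nitrile F5 (protonation of C5 from the same open face); i-Bu2AlH gives the aldehyde F6; enol acetylation (Ac2O, Et3N, DMAP) returns to the route at 21.

Further compounds
F1 | step 16 | tributylstannyl enolate of the C13 aldehyde, 2-{4,7-dimethyl-2-oxo-7-[(1R)-1-(tert-butyldimethylsilyloxy)-3-oxopropyl]bicyclo[3.1.1]hept-3-en-6-yl}prop-1-en-1-yl tributylstannyl ether | CCCC[Sn](CCCC)(CCCC)OC=C(C)[C@@H]2[C@H]3C(=O)C=C(C)[C@@H]2[C@@]3(C)[C@H](O[Si](C)(C)C(C)(C)C)CC=O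
F2 | step 16 | 9-(tert-butyldimethylsilyloxy)-7-hydroxy-1-oxolongipin-2-en-13-al | O=C[C@]1(C)[C@@H]2[C@H]3C(=O)C=C(C)[C@@H]2[C@@]3(C)[C@H](O[Si](C)(C)C(C)(C)C)C[C@H]1O
F3 | step 9 | (2E,5S,6E,8R)-8-[(tert-butyldimethylsilyl)oxy]-10,10-dimethoxy-3,7-dimethyl-1-(pyrrolidin-1-yl)-5-[(triethylsilyl)oxy]deca-2,6-dien-1-one | COC(OC)C[C@@H](O[Si](C)(C)C(C)(C)C)/C(C)=C/[C@@H](O[Si](CC)(CC)CC)C/C(C)=C/C(=O)N1CCCC1
F4 | step 9 | 1-{7-methyl-2-methylidene-7-[(1R)-1-(tert-butyldimethylsilyloxy)-3,3-dimethoxypropyl]-4-(triethylsilyloxy)bicyclo[3.1.1]heptan-6-ylidene}pyrrolidinium triflate | C1CC[N+](C1)=C2[C@H]3[C@@H](O[Si](CC)(CC)CC)CC(=C)[C@@H]2[C@@]3(C)[C@H](O[Si](C)(C)C(C)(C)C)CC(OC)OC.[O-]S(=O)(=O)C(F)(F)F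
F5 | step 14 | 2-{2-(tert-butyldimethylsilyloxy)-7-methyl-4-methylidene-7-[(1R)-1-(tert-butyldimethylsilyloxy)-3,3-dimethoxypropyl]bicyclo[3.1.1]hept-2-en-6-yl}propanenitrile | N#CC(C)[C@@H]2[C@H]3C(O[Si](C)(C)C(C)(C)C)=CC(=C)[C@@H]2[C@@]3(C)[C@H](O[Si](C)(C)C(C)(C)C)CC(OC)OC
F6 | step 14 | 2-{2-(tert-butyldimethylsilyloxy)-7-methyl-4-methylidene-7-[(1R)-1-(tert-butyldimethylsilyloxy)-3,3-dimethoxypropyl]bicyclo[3.1.1]hept-2-en-6-yl}propanal | O=CC(C)[C@@H]2[C@H]3C(O[Si](C)(C)C(C)(C)C)=CC(=C)[C@@H]2[C@@]3(C)[C@H](O[Si](C)(C)C(C)(C)C)CC(OC)OC
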